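**Plan**
- Retrosynthesis: a temporary C-3=C-4 double bond is added to the pinane ring (removed last). The spiro ether bond O-1'–C-2 is then opened to an enol plus an exocyclic diene. Finally C-2–C-3' and C-4'–C-4a' are cut together, which gives a C-2 carbene, a two-carbon alkenyl unit and syncarpic acid.
- Enabling feature: spiro C-2 of the bicyclo[3.1.1]heptane lies between bridgehead C-1 and ring C-3. With C-3=C-4 in place, a palladium allyl at C-2 has no β-hydrogen it can lose (only the bridgehead H), and a cation at C-2 is an allyl (verbenyl-type) cation that keeps the cyclobutane closed.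
- Forward: the bicycle comes from (+)-β-pinene (ozonolysis, dehydrogenation, tosylhydrazone) and the trione ring from 2',4',6'-trihydroxyacetophenone. The chain is joined at both ends in step 7, the dihydropyran ring is closed in step 8, and the ring alkene is reduced in step 9.
- Stereochemistry: C-1 and C-5 come from (+)-β-pinene. C-4' is relayed in step 7 (palladium anti to the gem-dimethyl bridge, nucleophile anti to palladium). C-2 is set in step 8 (oxygen enters anti to the gem-dimethyl bridge).

Key step: step 7

Remark: (1R,5R)-(+)-β-pinene, the enantiomer of the common (−)-form, is taken as commercially available.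
Remark: unprimed locants (C-1 to C-7) name the bicyclo[3.1.1]heptane part and primed locants (O-1', C-3', C-4', C-4a') the chromene part of the target; the same names are used for these atoms in open-chain intermediates.
Remark: catalyst-bound organopalladium states and acid–base salts of listed compounds are described in words and not numbered.

**Step 1**
Reactants: 1 (1R,5R)-(+)-β-pinene
Product: 3 (1S,5R)-(−)-nopinone, via secondary ozonide 2 (not isolated)
Conditions: O3, CH2Cl2, −78 °C; then Me2S, −78 °C to rt
Reagents that add atoms: ozone, [O-][O+]=O
Why: Ozonolysis with reductive work-up cleaves only the exocyclic C=CH2 bond and leaves the bridgehead stereocentres C-1 and C-5 untouched.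

**Step 2**
Reactants: 3 (1S,5R)-(−)-nopinone
Product: 4 (1S,5S)-(−)-apoverbenone
Conditions: 2-iodoxybenzoic acid (IBX, 2 equiv), DMSO, 70 °C
Reagents that add atoms: none
Why: IBX α,β-dehydrogenation of the ketone can only run toward C-3/C-4 because the other α-carbon is the bridgehead C-1.

**Step 3**
Reactants: 4 (1S,5S)-(−)-apoverbenone
Product: 5 apoverbenone N-tosylhydrazone
Conditions: TsNHNH2 (1.05 equiv), MeOH, 40 °C
Reagents that add atoms: 4-methylbenzenesulfonohydrazide, Cc1ccc(cc1)S(=O)(=O)NN
Why: Hydrazone condensation at the ketone; the ring locks the C=C–C=N unit s-trans, so the derived vinyldiazo compound cannot close to a pyrazole.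

**Step 4**
Reactants: 6 3-methylbut-1-yne
Product: 8 (E)-1-iodo-3-methylbut-1-ene, via alkenylalane 7 (not isolated)
Conditions: iBu2AlH, hexane, 50 °C; then I2, THF, −50 °C to rt
Reagents that add atoms: iodine, II; diisobutylaluminium hydride, CC(C)C[AlH]CC(C)C (aluminium stays only in 7)
Why: syn-Hydroalumination puts aluminium on the terminal carbon and iodinolysis with retention should give the (E)-alkenyl iodide (Zweifel procedure).

**Step 5**
Reactants: 9 2',4',6'-trihydroxyacetophenone
Product: 10 acetylsyncarpic acid
Conditions: MeI (6 equiv), NaOMe (5 equiv), MeOH, 0 °C to reflux; then aq. HCl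
Reagents that add atoms: iodomethane, CI
Why: Exhaustive C-methylation dearomatises the phloroglucinol ring at the two free ring carbons, the acetyl group blocking the third.

**Step 6**
Reactants: 10 acetylsyncarpic acid
Product: 11 syncarpic acid
Conditions: 6 M aq. HCl, reflux
Reagents that add atoms: none
Why: Acid-mediated retro-Claisen deacylation of the 2-acyl-1,3-dione removes the acetyl group as acetic acid.

**Step 7**
Reactants: 5 apoverbenone N-tosylhydrazone; 8 (E)-1-iodo-3-methylbut-1-ene (1.3 equiv); 11 syncarpic acid (1.5 equiv)
Product: 13 diene–trione (2-substituted syncarpic acid with exocyclic (E)-alkene and ring C-3=C-4), via vinyldiazo compound 12 (not isolated)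
Conditions: Pd2(dba)3·CHCl3 (2.5 mol %), PPh3 (15 mol %), LiOt-Bu (3.2 equiv), 1,4-dioxane, 80 °C, sealed tube
Reagents that add atoms: none
Why: Proposed new method: oxidative addition of 8 to zerovalent palladium, capture of vinyldiazo compound 12 (Bamford–Stevens from 5) as an alkenylpalladium carbene and migratory insertion of the alkenyl group join C-2 to C-3' and leave an η3-allylpalladium over C-2, C-3' and C-4' that is conjugated with the ring C-3=C-4 bond, and outer-sphere attack of lithium syncarpate at the acyclic terminus C-4' forms the C-4'–C-4a' bond and returns zerovalent palladium. The closest known reaction type is the palladium-catalysed three-component coupling of vinyl halides, diazo compounds or N-tosylhydrazones and stabilised carbon nucleophiles (carbene insertion followed by Tsuji–Trost alkylation), extended here to a ketone-derived vinylcarbene. No ring is closed in this step. The new stereocentre C-4' is controlled by the pinene: palladium should sit on the face of the planar dienyl system anti to the gem-dimethyl bridge, the isopropyl group is syn, the flat ring CH= takes the anti position at C-2, and the nucleophile enters anti to the metal, which should give the (R)-centre drawn in 13. The step needs attack at C-4' and not at ring C-4 or C-2, and no β-hydride elimination to a Barluenga-type diene; C-4 can only be reached anti to palladium past the gem-dimethyl bridge, C-2 is fully substituted, and the only sp3 neighbour of C-2 is bridgehead C-1, whose hydrogen cannot be eliminated, which is the purpose of the temporary ring double bond.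

**Step 8**
Reactants: 13 diene–trione
Product: 14 spiro dihydropyran with ring C-3=C-4
Conditions: camphorsulfonic acid (5 mol %), CH2Cl2, −20 to 0 °C
Reagents that add atoms: none
Why: Acid-catalysed hydroalkoxylation of the 1,3-diene: protonation at C-3' gives the C-2/C-4 allyl cation, which should not open the cyclobutane as a pinan-2-yl cation does, and the enol oxygen closes the six-membered ring at the tertiary terminus C-2 from the face anti to the gem-dimethyl bridge, which sets the spiro centre.

**Step 9**
Reactants: 14 spiro dihydropyran with ring C-3=C-4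
Product: 15 target
Conditions: 2-nitrobenzenesulfonohydrazide (NBSH, 5 equiv), Et3N, CH2Cl2, rt
Reagents that add atoms: none
Why: Diimide generated from NBSH transfers two hydrogens to the strained cis-disubstituted ring alkene only, leaving the tetrasubstituted vinylogous ester C=C and the allylic C–O bond intact and creating no stereocentre.

**Compound list**
1 | (1R,5R)-(+)-β-pinene (6,6-dimethyl-2-methylidenebicyclo[3.1.1]heptane) | C=C1CC[C@@H]2C[C@H]1C2(C)C | starting material
2 | secondary ozonide of 1 (spiro-1,2,4-trioxolane at C-2, both spiro epimers) | C1OC2(CC[C@@H]3C[C@H]2C3(C)C)OO1 | intermediate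
3 | (1S,5R)-(−)-nopinone (6,6-dimethylbicyclo[3.1.1]heptan-2-one) | O=C1CC[C@@H]2C[C@H]1C2(C)C | intermediate
4 | (1S,5S)-(−)-apoverbenone (6,6-dimethylbicyclo[3.1.1]hept-3-en-2-one) | O=C1C=C[C@@H]2C[C@H]1C2(C)C | intermediate
5 | N'-[(1S,5S)-6,6-dimethylbicyclo[3.1.1]hept-3-en-2-ylidene]-4-methylbenzenesulfonohydrazide (C=N geometry not defined) | Cc1ccc(cc1)S(=O)(=O)NN=C1C=C[C@@H]2C[C@H]1C2(C)C | intermediate
6 | 3-methylbut-1-yne | CC(C)C#C | starting material
7 | (E)-diisobutyl(3-methylbut-1-en-1-yl)alane | CC(C)/C=C/[Al](CC(C)C)CC(C)C | intermediate
8 | (E)-1-iodo-3-methylbut-1-ene | CC(C)/C=C/I | intermediate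
9 | 2',4',6'-trihydroxyacetophenone | CC(=O)c1c(O)cc(O)cc1O | starting material
10 | acetylsyncarpic acid (2-acetyl-3-hydroxy-4,4,6,6-tetramethylcyclohex-2-ene-1,5-dione) | CC(=O)C1=C(O)C(C)(C)C(=O)C(C)(C)C1=O | intermediate
11 | syncarpic acid (2,2,4,4-tetramethylcyclohexane-1,3,5-trione) | CC1(C)C(=O)CC(=O)C(C)(C)C1=O | intermediate
12 | (1S,5S)-2-diazo-6,6-dimethylbicyclo[3.1.1]hept-3-ene | [N-]=[N+]=C1C=C[C@@H]2C[C@H]1C2(C)C | intermediate
13 | 3-hydroxy-4,4,6,6-tetramethyl-2-{(2R)-3-methyl-1-[(E)-(1S,5S)-6,6-dimethylbicyclo[3.1.1]hept-3-en-2-ylidene]butan-2-yl}cyclohex-2-ene-1,5-dione (side chain cis to ring CH=) | CC(C)[C@H](/C=C1\C=C[C@@H]2C[C@H]1C2(C)C)C1=C(O)C(C)(C)C(=O)C(C)(C)C1=O | intermediate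
14 | (1S,2R,4'S,5S)-4'-isopropyl-6,6,6',6',8',8'-hexamethyl-3',4'-dihydrospiro[bicyclo[3.1.1]hept-3-ene-2,2'-chromene]-5',7'(6'H,8'H)-dione (ether oxygen anti to the gem-dimethyl bridge) | CC(C)[C@@H]1C[C@]2(C=C[C@@H]3C[C@H]2C3(C)C)OC2=C1C(=O)C(C)(C)C(=O)C2(C)C | intermediate
15 | (1S,2S,4'S,5R)-4'-isopropyl-6,6,6',6',8',8'-hexamethyl-3',4'-dihydrospiro[bicyclo[3.1.1]heptane-2,2'-chromene]-5',7'(6'H,8'H)-dione | CC(C)[C@@H]1C[C@]2(CC[C@@H]3C[C@H]2C3(C)C)OC2=C1C(=O)C(C)(C)C(=O)C2(C)C | target

**Step count and risks**
Total steps: 9. Longest linear sequence: 6 (steps 1, 2, 3, 7, 8, 9).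

Steps most likely to fail:

1. Step 7 (proposed new method). What may go wrong: capture of the allyl intermediate at oxygen or at the ring terminus, dimerisation of the carbene to the azine, and loss of diastereoselectivity at C-4' if the two allyl geometries react at similar rates. Fallback with known chemistry, setting out from 4 and 8 and returning at 13: iodide 8 is exchanged with t-BuLi (2 equiv, Et2O, −78 °C) to (E)-3-methylbut-1-enyllithium F1. This adds 1,2 to enone 4 anti to the gem-dimethyl bridge and gives, after aqueous work-up, the tertiary bis-allylic alcohol (1S,2S,5S)-6,6-dimethyl-2-[(E)-3-methylbut-1-en-1-yl]bicyclo[3.1.1]hept-3-en-2-ol F2. Direct Tsuji–Trost alkylation of 11 with F2 (Pd(PPh3)4, THF, 50 °C, the acidic trione ionising the alcohol) should pass through the same dienylpalladium complex and give 13.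

2. Step 8. What may go wrong: fragmentation of the cyclobutane from the cation, protonation at C-4 followed by five-membered closure at C-3', and re-ionisation of the tertiary allylic ether with erosion of the spiro configuration. Fallback setting out from 13 and returning at 14: iodoenoletherification with N-iodosuccinimide (NaHCO3, CH2Cl2, −40 °C) puts iodine on C-3' and the enol oxygen on C-2 without a Brønsted acid, giving the 3'-iodo spiro ether F3. Bu3SnH with AIBN (toluene, 80 °C) then removes the iodine to give 14.

3. Step 9. What may go wrong: slow hydrogen transfer to the ring alkene, which is flanked by the spiro centre and a bridgehead, so that diimide disproportionates before reduction is complete. Fallback setting out from 14 and returning at 15: homogeneous hydrogenation with H2 (1 atm) and [Ir(cod)(PCy3)(py)]PF6 in CH2Cl2, which replaces the pericyclic hydrogen transfer by inner-sphere hydride addition; this fallback makes no new compound (F0).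

**Further compounds**
F1 | step 7 | (E)-3-methylbut-1-enyllithium | CC(C)/C=C/[Li]
F2 | step 7 | (1S,2S,5S)-6,6-dimethyl-2-[(E)-3-methylbut-1-en-1-yl]bicyclo[3.1.1]hept-3-en-2-ol | CC(C)/C=C/[C@]1(O)C=C[C@@H]2C[C@H]1C2(C)C
F3 | step 8 | 3'-iodo derivative of 14 (iodine on C-3', configuration there not defined) | CC(C)[C@@H]1C(I)[C@]2(C=C[C@@H]3C[C@H]2C3(C)C)OC2=C1C(=O)C(C)(C)C(=O)C2(C)C
F0 | step 9 | none | none
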